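Leave grey, teal and amber stirring at their set temperatures until 4.0 h, and change no bath.

| flask | L | temperature | remark | time |
|---|---|---|---|---|
| autumn | 0.050 M | 60 °C | run made earlier |  |
| midnight | 0.075 M | 82 °C | run made earlier |  |
| grey | 0.10 M | 50 °C |  | 4.0 h |
| teal | 0.10 M | 70 °C |  | 4.0 h |
| amber | 0.10 M | 90 °C |  | 4.0 h |

- autumn (time / h: J / %, L / %): 0.250: 0.9, 97.8; 0.417: 0.2, 97.4; 0.500: 0.8, 97.0; 0.833: 0.3, 93.6; 1.33: 1.0, 90.7; 2.00: 1.3, 88.0; 3.00: 3.2, 81.5
- midnight (time / min: J / %, L / %): 5.00: 1.3, 96.6; 8.00: 0.4, 94.7; 10.0: 0.6, 93.1; 15.0: 2.3, 88.6; 25.0: 3.1, 83.0; 40.0: 6.1, 74.6; 60.0: 7.8, 64.2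

(each reading ± 0.5 percentage points)

- the flask with the highest amount of J, in percent of the L charged ("all alike" if they lie within 1.5 percentage points) (grey / teal / amber / all alike)
- final J, as a percentage of the L charged, in grey
- final J, as a percentage of the L charged, in teal
- final J, as a percentage of the L charged, in amber

- the analysis behind the earlier runs scatters by 0.5 percentage points, standard deviation

Each flask starts as pure L, and J grows from it. At its last reading autumn had lost L and gained 3.2% J, a ratio of 0.173; midnight gives 0.218. This ratio of J gained to L lost is the J share or selectivity, a reading for one moment of one run that carries the scatter of the analysis. It stands higher in midnight, but temperature and concentration changed together there, so don't read one flask's J from another's without saying which share is used.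

Our own reckoning takes the first-order pace of L in each run, 0.0682 h⁻¹ in autumn and 0.443 h⁻¹ in midnight. Over 4.0 h these paces lose 23.9% and 83.0% of the L.

Grey, colder than autumn, estimated high with autumn's share and pace: J about 0.173 × 23.9% = 4.13%

Amber, hotter than midnight, estimated with midnight's share and pace, and no bound: J about 0.218 × 83.0% = 18.1%

Teal lies between these, and we expect amber highest. The forecast also names amber, with 1.2%, 8.8% and 25%, the last above our amber estimate: “A hidden intermediate would raise amber”.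

The flasks give 1.09% in grey, 8.22% in teal and 32.9% in amber.

    2 L → E (k = 1.30 M⁻¹ h⁻¹, Ea = 65.0 kJ mol⁻¹)
    L ⇌ J (K = 5.30, k = 0.200 h⁻¹, Ea = 103 kJ mol⁻¹, ΔH = −49.0 kJ mol⁻¹)
    Q ⇌ Z (K = 5.40, k = 5.10 h⁻¹, Ea = 105 kJ mol⁻¹, ΔH = −3.00 kJ mol⁻¹)
    J ⇌ Q (K = 0.0960, k = 0.230 h⁻¹, Ea = 122 kJ mol⁻¹, ΔH = 0 kJ mol⁻¹)
    L ⇌ D (K = 0.460, k = 0.160 h⁻¹, Ea = 105 kJ mol⁻¹, ΔH = −47.0 kJ mol⁻¹)
    Z ⇌ L (k = 0.120 h⁻¹, Ea = 130 kJ mol⁻¹)
    2 L → G (k = 0.0100 M⁻¹ h⁻¹, Ea = 90.0 kJ mol⁻¹)
    (constants at 90 °C)

At the start of grey, L went to E at 6.2 times the rate at which it went to J, forward steps alone, and grey's J share at 4.0 h is 0.0825, below midnight's 0.218. Amber's share is 0.380, above it. The neighbouring flask at 75 °C ends with 12.6% J and 38% L, a J share of 0.203.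

The earlier runs and the new flask are simulated for an exercise; noise was put on by code.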